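**Retrosynthetic overview**
1. The target is epiafzelechin-(4β→8)-epigallocatechin (upper unit: rings A/C/B; lower unit: rings D/F/E). The last disconnection is global hydrogenolysis of eight benzyl ethers and one bromine cap on upper C-8.
2. Key disconnections: the interflavan bond (upper C-4 to lower C-8) and the lower C-4–C-4a bond of pyran ring F. Both are made in one flask on ring D, from an open-chain epoxy aryl ether and a 4-alkoxy-8-bromo-epiafzelechin.
3. Enabling feature: ring D is a phloroglucinol ring. Its C-4a is ortho to the ring oxygen O-1 and to the C-5 oxygen and para to the C-7 oxygen, so it can open a terminal epoxide hung on O-1 (6-endo). C-8 of the same ring (ortho to O-1 and the C-7 oxygen, para to the C-5 oxygen) then takes the flavan-4-yl cation.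
4. Each C-2/C-3 pair comes from an aryl vinyl carbinol by Sharpless kinetic resolution (oxirane carbon = future C-3) and Mitsunobu inversion with 3,5-bis(benzyloxy)phenol (future C-2 and O-1).
5. Ring order: aryl rings A, B, D and E are bought. Ring C is closed first (gold-catalysed epoxy-arene cyclisation, upper unit), followed by C-8 bromination and C-4 oxidation. Ring F is closed last, in the key step.

Key step: step 10

Remark: 4-(benzyloxy)benzaldehyde, 3,4,5-tris(benzyloxy)benzaldehyde and 3,5-bis(benzyloxy)phenol are taken as catalogue compounds; α/β refer to the usual flavan drawing, in which the 2-aryl group of a (2R)-flavan is α.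

**Route**

Step 1
Reactants: 1 4-(benzyloxy)benzaldehyde
Product: 2 rac-1-[4-(benzyloxy)phenyl]prop-2-en-1-ol
Conditions: vinylmagnesium bromide (1.2 equiv), THF, 0 °C to rt; aq. NH4Cl
Reagents that add atoms: vinylmagnesium bromide, C=C[Mg]Br
Why: Grignard 1,2-addition to the aldehyde should give the racemic aryl vinyl carbinol cleanly, and its stereocentre is resolved in step 2.

Step 2
Reactants: 2 rac-1-[4-(benzyloxy)phenyl]prop-2-en-1-ol
Product: 3 (S)-[4-(benzyloxy)phenyl][(2R)-oxiran-2-yl]methanol (erythro epoxy alcohol)
Conditions: Ti(OiPr)4 (0.2 equiv), L-(+)-diisopropyl tartrate (0.24 equiv), t-BuOOH in decane (0.45 equiv), 4 Å MS, CH2Cl2, −20 °C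
Reagents that add atoms: tert-butyl hydroperoxide, CC(C)(C)OO
Why: Sharpless kinetic resolution (titanium tartrate epoxidation of a secondary allylic alcohol): with L-(+)-diisopropyl tartrate the (R)-enantiomer of 2 should be epoxidised much faster than the (S)-enantiomer and with erythro selectivity, so that stopping below half conversion should give 3 with the oxirane carbon R and the carbinol carbon S (a change of label only, caused by the new CIP ranks), both set by the tartrate.

Step 3
Reactants: 3 (S)-[4-(benzyloxy)phenyl][(2R)-oxiran-2-yl]methanol; 4 3,5-bis(benzyloxy)phenol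
Product: 5 (2R)-2-{(R)-[4-(benzyloxy)phenyl][3,5-bis(benzyloxy)phenoxy]methyl}oxirane (threo epoxy aryl ether)
Conditions: PPh3 (1.3 equiv), DIAD (1.3 equiv), toluene, 0 °C to rt
Reagents that add atoms: none
Why: Mitsunobu etherification: the phenol should displace the oxyphosphonium group by SN2 with inversion (S to R), which turns the erythro epoxy alcohol into the threo aryl ether that maps onto a 2,3-cis flavan, while the oxirane stereocentre is untouched and toluene at low temperature holds back ionisation of the benzylic centre.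

Step 4
Reactants: 5 (2R)-2-{(R)-[4-(benzyloxy)phenyl][3,5-bis(benzyloxy)phenoxy]methyl}oxirane
Product: 6 5,7,4′-tri-O-benzyl-(−)-epiafzelechin, (2R,3R)-5,7-bis(benzyloxy)-2-[4-(benzyloxy)phenyl]chroman-3-ol
Conditions: AuCl3 (5 mol %), AgOTf (15 mol %), tetramethylthiourea (5 mol %), 4 Å MS, CH2Cl2, 0 °C to rt
Reagents that add atoms: none
Why: Gold-catalysed intramolecular Friedel–Crafts epoxy-arene cyclialkylation, a known way from such epoxy aryl ethers to flavan-3-ols: the ring A carbon ortho to the ether oxygen should open the gold-bound epoxide at its terminal CH2 (6-endo-tet), closing ring C without touching C-2 or C-3, so the threo relation of 5 becomes the (2R,3R) cis relation of 6.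

Step 5
Reactants: 6 5,7,4′-tri-O-benzyl-(−)-epiafzelechin
Product: 7 8-bromo-5,7,4′-tri-O-benzyl-epiafzelechin, (2R,3R)-8-bromo-5,7-bis(benzyloxy)-2-[4-(benzyloxy)phenyl]chroman-3-ol
Conditions: NBS (1.0 equiv), CH2Cl2, −78 to −40 °C
Reagents that add atoms: N-bromosuccinimide, O=C1CCC(=O)N1Br
Why: Electrophilic aromatic bromination: NBS should attack C-8 of the 5,7-di-O-benzylated ring A, which is more accessible than C-6 flanked by two benzyloxy groups, and the bromine then blocks the only nucleophilic site that could make the later electrophile condense with itself.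

Step 6
Reactants: 7 8-bromo-5,7,4′-tri-O-benzyl-epiafzelechin
Product: 8 8-bromo-5,7,4′-tri-O-benzyl-4β-(2-ethoxyethoxy)epiafzelechin, (2R,3R,4S)-8-bromo-5,7-bis(benzyloxy)-2-[4-(benzyloxy)phenyl]-4-(2-ethoxyethoxy)chroman-3-ol
Conditions: DDQ (2 equiv), 2-ethoxyethanol (10 equiv), CH2Cl2, rt
Reagents that add atoms: 2-ethoxyethanol, CCOCCO
Why: DDQ benzylic oxidation: hydride abstraction from C-4 should give the cation stabilised by O-1 and the 5- and 7-benzyloxy groups, which 2-ethoxyethanol traps from the β face (anti to the α-oriented 2-aryl and 3-hydroxyl groups) to give the 4β ether, a configuration of no consequence because C-4 is ionised again in step 10.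

Step 7
Reactants: 9 3,4,5-tris(benzyloxy)benzaldehyde
Product: 10 rac-1-[3,4,5-tris(benzyloxy)phenyl]prop-2-en-1-ol
Conditions: vinylmagnesium bromide (1.2 equiv), THF, 0 °C to rt; aq. NH4Cl
Reagents that add atoms: vinylmagnesium bromide, C=C[Mg]Br
Why: Grignard 1,2-addition to the aldehyde should give the racemic carbinol for the lower unit, to be resolved in step 8.

Step 8
Reactants: 10 rac-1-[3,4,5-tris(benzyloxy)phenyl]prop-2-en-1-ol
Product: 11 (S)-[(2R)-oxiran-2-yl][3,4,5-tris(benzyloxy)phenyl]methanol (erythro epoxy alcohol)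
Conditions: Ti(OiPr)4 (0.2 equiv), L-(+)-diisopropyl tartrate (0.24 equiv), t-BuOOH in decane (0.45 equiv), 4 Å MS, CH2Cl2, −20 °C
Reagents that add atoms: tert-butyl hydroperoxide, CC(C)(C)OO
Why: Sharpless kinetic resolution as in step 2: the tartrate should select the (R)-carbinol and the erythro face, setting the oxirane carbon (future lower C-3) as R and leaving the carbinol carbon S.

Step 9
Reactants: 11 (S)-[(2R)-oxiran-2-yl][3,4,5-tris(benzyloxy)phenyl]methanol; 4 3,5-bis(benzyloxy)phenol
Product: 12 (2R)-2-{(R)-[3,5-bis(benzyloxy)phenoxy][3,4,5-tris(benzyloxy)phenyl]methyl}oxirane (threo epoxy aryl ether)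
Conditions: PPh3 (1.3 equiv), DIAD (1.3 equiv), toluene, 0 °C to rt
Reagents that add atoms: none
Why: Mitsunobu etherification with SN2 inversion at the carbinol carbon (S to R) should set the future lower C-2 and install O-1 and ring D in one step, the 3,4,5-trialkoxyphenyl group being a poorer cation stabiliser than the aryl group of step 3.

Step 10
Reactants: 12 (2R)-2-{(R)-[3,5-bis(benzyloxy)phenoxy][3,4,5-tris(benzyloxy)phenyl]methyl}oxirane (1.25 equiv) and 8 8-bromo-5,7,4′-tri-O-benzyl-4β-(2-ethoxyethoxy)epiafzelechin
Product: 14 8-bromo-5,7,4′-tri-O-benzyl-epiafzelechin-(4β→8)-5,7,3′,4′,5′-penta-O-benzyl-epigallocatechin, via penta-O-benzyl-epigallocatechin 13 (not isolated)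
Conditions: AuCl3 (5 mol %), AgOTf (30 mol %), tetramethylthiourea (5 mol %), 4 Å MS, CH2Cl2, 0 °C to rt until 12 is consumed; then −30 °C, 8 (0.8 equiv based on 12) added slowly in CH2Cl2, warm to 0 °C
Reagents that add atoms: none
Why: Proposed new method: one charge of oxophilic triflate Lewis acid (Au(OTf)3 formed from AuCl3 and AgOTf, with AgOTf left over) is asked to run two Friedel–Crafts alkylations on ring D in sequence, which as a telescoped pair is new, while each half has a close known type, namely the gold-catalysed cyclialkylation of aryl glycidyl ethers to chroman-3-ols and the triflate-promoted coupling of 4-alkoxyflavans with flavan-3-ol nucleophiles. In the first event the epoxide oxygen of 12 binds gold and the ring D carbon ortho to the ether oxygen attacks the terminal CH2, which closes ring F in a 6-endo-tet mode and leaves C-2 and C-3 untouched, so the 2,3-cis relation of 13 is the threo relation already present in 12. The 6-endo mode should be secured by the unhindered primary terminus, by the inductive deactivation of the internal epoxide carbon through the neighbouring aryloxy-bearing carbon and by the strain of the alternative five-membered closure, and only the two equivalent ortho positions can reach the epoxide, so a single chroman should form. In the second event the 2-ethoxyethoxy group of 8 ionises to the C-4 cation (stabilised by O-1 and the 5- and 7-benzyloxy groups), and C-8 of 13, ortho to O-1 and the 7-benzyloxy group and para to the 5-benzyloxy group, attacks it. The new stereocentre at upper C-4 is set by the substrate: the 2-aryl group and the 3-hydroxyl both lie on the α face, so the nucleophile should enter from the β face and give the 3,4-trans (4β→8) bond. Adding 8 only after the epoxide is consumed keeps the open-chain arene from being alkylated para to its ether oxygen, the bromine on C-8 of 8 stops self-condensation of the electrophile, and C-8 of 13 is preferred over its more hindered C-6.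

Step 11
Reactants: 14 8-bromo-5,7,4′-tri-O-benzyl-epiafzelechin-(4β→8)-5,7,3′,4′,5′-penta-O-benzyl-epigallocatechin
Product: 15 epiafzelechin-(4β→8)-epigallocatechin, (2R,3R,4R)-2-(4-hydroxyphenyl)-4-[(2R,3R)-3,5,7-trihydroxy-2-(3,4,5-trihydroxyphenyl)chroman-8-yl]chroman-3,5,7-triol
Conditions: H2 (1 atm), Pd(OH)2/C, NaOAc (1.5 equiv), THF/MeOH/H2O, rt; filtration under argon, lyophilisation
Reagents that add atoms: none
Why: Catalytic hydrogenolysis should cleave the eight benzyl ethers and, as is known for bromine-capped benzylated flavans, the aryl C–Br bond in the same operation, with NaOAc taking up the HBr so that the acid-labile interflavan bond and all five stereocentres stay untouched.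

**Compound list**
1 | 4-(benzyloxy)benzaldehyde | O=Cc1ccc(OCc2ccccc2)cc1 | starting material
2 | rac-1-[4-(benzyloxy)phenyl]prop-2-en-1-ol | OC(C=C)c1ccc(OCc2ccccc2)cc1 | intermediate
3 | (S)-[4-(benzyloxy)phenyl][(2R)-oxiran-2-yl]methanol | O[C@@H](c1ccc(OCc2ccccc2)cc1)[C@H]1CO1 | intermediate
4 | 3,5-bis(benzyloxy)phenol | Oc1cc(OCc2ccccc2)cc(OCc2ccccc2)c1 | starting material
5 | (2R)-2-{(R)-[4-(benzyloxy)phenyl][3,5-bis(benzyloxy)phenoxy]methyl}oxirane | c1ccccc1COc1ccc([C@@H](Oc2cc(OCc3ccccc3)cc(OCc3ccccc3)c2)[C@H]2CO2)cc1 | intermediate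
6 | 5,7,4′-tri-O-benzyl-(−)-epiafzelechin, (2R,3R) | c1ccccc1COc1ccc([C@H]2Oc3cc(OCc4ccccc4)cc(OCc4ccccc4)c3C[C@H]2O)cc1 | intermediate
7 | 8-bromo-5,7,4′-tri-O-benzyl-epiafzelechin, (2R,3R) | c1ccccc1COc1ccc([C@H]2Oc3c(Br)c(OCc4ccccc4)cc(OCc4ccccc4)c3C[C@H]2O)cc1 | intermediate
8 | 8-bromo-5,7,4′-tri-O-benzyl-4β-(2-ethoxyethoxy)epiafzelechin, (2R,3R,4S) | c1ccccc1COc1ccc([C@H]2Oc3c(Br)c(OCc4ccccc4)cc(OCc4ccccc4)c3[C@H](OCCOCC)[C@H]2O)cc1 | intermediate
9 | 3,4,5-tris(benzyloxy)benzaldehyde | O=Cc1cc(OCc2ccccc2)c(OCc2ccccc2)c(OCc2ccccc2)c1 | starting material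
10 | rac-1-[3,4,5-tris(benzyloxy)phenyl]prop-2-en-1-ol | OC(C=C)c1cc(OCc2ccccc2)c(OCc2ccccc2)c(OCc2ccccc2)c1 | intermediate
11 | (S)-[(2R)-oxiran-2-yl][3,4,5-tris(benzyloxy)phenyl]methanol | O[C@@H](c1cc(OCc2ccccc2)c(OCc2ccccc2)c(OCc2ccccc2)c1)[C@H]1CO1 | intermediate
12 | (2R)-2-{(R)-[3,5-bis(benzyloxy)phenoxy][3,4,5-tris(benzyloxy)phenyl]methyl}oxirane | c1ccccc1COc1cc(OCc2ccccc2)cc(O[C@H](c2cc(OCc3ccccc3)c(OCc3ccccc3)c(OCc3ccccc3)c2)[C@H]2CO2)c1 | intermediate
13 | 5,7,3′,4′,5′-penta-O-benzyl-(−)-epigallocatechin, (2R,3R)-5,7-bis(benzyloxy)-2-[3,4,5-tris(benzyloxy)phenyl]chroman-3-ol | c1c(OCc2ccccc2)cc(OCc2ccccc2)c2c1O[C@H](c1cc(OCc3ccccc3)c(OCc3ccccc3)c(OCc3ccccc3)c1)[C@H](O)C2 | intermediate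
14 | 8-bromo-5,7,4′-tri-O-benzyl-epiafzelechin-(4β→8)-5,7,3′,4′,5′-penta-O-benzyl-epigallocatechin (geometry as in 15; the CIP label of upper C-4 reads S here because bromine on C-8 raises the rank of C-4a) | c1ccccc1COc1ccc([C@H]2Oc3c(Br)c(OCc4ccccc4)cc(OCc4ccccc4)c3[C@H](c3c(OCc4ccccc4)cc(OCc4ccccc4)c4c3O[C@H](c3cc(OCc5ccccc5)c(OCc5ccccc5)c(OCc5ccccc5)c3)[C@H](O)C4)[C@H]2O)cc1 | intermediate
15 | epiafzelechin-(4β→8)-epigallocatechin, (2R,3R,4R)-2-(4-hydroxyphenyl)-4-[(2R,3R)-3,5,7-trihydroxy-2-(3,4,5-trihydroxyphenyl)chroman-8-yl]chroman-3,5,7-triol | Oc1ccc([C@H]2Oc3cc(O)cc(O)c3[C@H](c3c(O)cc(O)c4c3O[C@H](c3cc(O)c(O)c(O)c3)[C@H](O)C4)[C@H]2O)cc1 | target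

**Step count and risks**

Total steps: 11. Longest linear sequence: 8 (steps 1 to 6, then 10 and 11).

Steps most likely to fail:

1. Step 10 (proposed new method). What may go wrong: loss of Lewis acid activity after the ring closure (binding to the new 3-hydroxyl or to the thiourea), or ionisation of the electrophile faster than its capture, so that it decomposes or oligomerises before the interflavan bond forms. Fallback (known chemistry; two separately isolated operations instead of one flask): setting out from 12, the ring closure is run alone under the conditions of step 4 and 13 is isolated by chromatography. 13 (1.5 equiv) and 8 are then coupled with TMSOTf (0.1 equiv) in CH2Cl2 at −78 °C, the established promoter for 4-alkoxyflavan electrophiles, which comes back to the route at 14.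

2. Step 3. What may go wrong: partial ionisation of the 4-benzyloxybenzylic oxyphosphonium intermediate, so that inversion is incomplete and the erythro ether (which leads to the 2,3-trans flavan) forms beside 5. Fallback (no SN2 step at the benzylic carbon; the C-2 configuration comes from a catalyst): setting out from 2, acid-catalysed 1,3-transposition (cat. p-TsOH, aqueous THF) should give (E)-3-[4-(benzyloxy)phenyl]prop-2-en-1-ol F1. Methyl chloroformate and pyridine should then give (E)-3-[4-(benzyloxy)phenyl]allyl methyl carbonate F2. Iridium-catalysed asymmetric allylic etherification of F2 with the lithium salt of 4 ([Ir(cod)Cl]2, a chiral phosphoramidite, THF, rt) should give the branched ether (S)-1-{1-[4-(benzyloxy)phenyl]allyloxy}-3,5-bis(benzyloxy)benzene F3. Epoxidation of its terminal alkene (mCPBA, NaHCO3, CH2Cl2) is expected to show little facial control, so the oxirane epimer is removed by chromatography, which comes back to the route at 5.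

3. Step 11. What may go wrong: slow hydrogenolytic loss of the bromine, which sits between a ring oxygen and a benzyloxy group, so that the free polyphenol is exposed for a long time to bromide, acid or buffer and suffers interflavan cleavage or autoxidation of the trihydroxyphenyl ring. Fallback (bromine removed by metalation before any phenol is free): setting out from 14, bromine–lithium exchange (n-BuLi, THF, −78 °C; MeOH quench) should give 5,7,4′-tri-O-benzyl-epiafzelechin-(4β→8)-5,7,3′,4′,5′-penta-O-benzyl-epigallocatechin F4. Its buffer-free hydrogenolysis (H2, Pd(OH)2/C, THF/MeOH/H2O) comes back to the route at 15.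

**Further compounds**
F0 | step 10 | none | none
F1 | step 3 | (E)-3-[4-(benzyloxy)phenyl]prop-2-en-1-ol | OC/C=C/c1ccc(OCc2ccccc2)cc1
F2 | step 3 | (E)-3-[4-(benzyloxy)phenyl]allyl methyl carbonate | COC(=O)OC/C=C/c1ccc(OCc2ccccc2)cc1
F3 | step 3 | (S)-1-{1-[4-(benzyloxy)phenyl]allyloxy}-3,5-bis(benzyloxy)benzene | c1ccccc1COc1ccc([C@@H](Oc2cc(OCc3ccccc3)cc(OCc3ccccc3)c2)C=C)cc1
F4 | step 11 | 5,7,4′-tri-O-benzyl-epiafzelechin-(4β→8)-5,7,3′,4′,5′-penta-O-benzyl-epigallocatechin | c1ccccc1COc1ccc([C@H]2Oc3cc(OCc4ccccc4)cc(OCc4ccccc4)c3[C@H](c3c(OCc4ccccc4)cc(OCc4ccccc4)c4c3O[C@H](c3cc(OCc5ccccc5)c(OCc5ccccc5)c(OCc5ccccc5)c3)[C@H](O)C4)[C@H]2O)cc1
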